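**Plan**
- Retrosynthesis: the two phenols are masked as benzyl ethers and the acetoxymethyl carbon on C2 is traced back to a vinyl group. C1–C1′ and C1–C2 are then cut together, followed by the allylsilane C=C (metathesis), the aryl–CHO bond and finally C3–C4.
- Enabling feature: C1 is benzylic to ring A and para to the C6 methoxyl. It can therefore enter as an aryl aldehyde carbon, take C2 from a tethered allylsilane and then, as a methoxyl-stabilised cation, take C1′ of 2,6-dimethoxyphenol.
- Forward: the ring A building block (a 2-bromobenzyl bromide) is joined to a four-carbon chain at C3–C4. Formylation and cross-metathesis give the aldehyde–allylsilane, and ring B closes while ring C is attached in one flask. The vinyl group is then cut to CH2OH, both arms are acetylated and the benzyl ethers are removed.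
- Stereochemistry: C3 comes from (R)-4-benzyl-2-oxazolidinone (auxiliary alkylation). C2 is relayed from C3 in a chair-like closure (2,3-trans), and C1 from C2 by anti attack on the cation (1,2-trans).

Key step: step 10

Remark: tetralin numbering is used (C1 carries ring C, C2 and C3 carry the acetoxymethyl arms, C4 is the benzylic CH2, ring A is the fused benzene ring, ring B the carbocycle); O-benzylvanillin is taken as a catalogue compound, and a TBDPS ether is chosen for the C3 arm because it should resist BF3·OEt2 better than a TBS ether.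

**Route**

Step 1
Reactants: 1 4-(benzyloxy)-3-methoxybenzaldehyde
Product: 2 4-(benzyloxy)-2-bromo-5-methoxybenzaldehyde
Conditions: Br2, NaOAc, AcOH, rt
Reagents that add atoms: bromine, BrBr
Why: Electrophilic aromatic bromination should go to the position para to the methoxyl and ortho to the formyl group, the most activated open site, as in the bromination of veratraldehyde.

Step 2
Reactants: 2 4-(benzyloxy)-2-bromo-5-methoxybenzaldehyde
Product: 3 [4-(benzyloxy)-2-bromo-5-methoxyphenyl]methanol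
Conditions: NaBH4, MeOH, 0 °C
Reagents that add atoms: none
Why: Borohydride reduction of the aryl aldehyde should leave the aryl bromide and the benzyl ether untouched.

Step 3
Reactants: 3 [4-(benzyloxy)-2-bromo-5-methoxyphenyl]methanol
Product: 4 1-(benzyloxy)-5-bromo-4-(bromomethyl)-2-methoxybenzene
Conditions: PBr3, CH2Cl2, 0 °C
Reagents that add atoms: phosphorus tribromide, BrP(Br)Br
Why: Conversion of a primary benzylic alcohol into its bromide by PBr3 (bromide displacement on the phosphite ester) is routine for electron-rich benzyl alcohols.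

Step 4
Reactants: 5 (R)-4-benzyl-2-oxazolidinone; 6 but-3-enoic acid
Product: 8 (4R)-4-benzyl-3-(but-3-enoyl)-1,3-oxazolidin-2-one, via but-3-enoic pivalic anhydride 7 (not isolated)
Conditions: PivCl, Et3N, THF, −20 °C; then LiCl, 5, −20 °C → rt
Reagents that add atoms: none
Why: N-Acylation of the oxazolidinone through the mixed pivalic anhydride (LiCl/Et3N variant) should be mild enough to keep the β,γ-double bond out of conjugation; no stereocentre is formed.

Step 5
Reactants: 8 (4R)-4-benzyl-3-(but-3-enoyl)-1,3-oxazolidin-2-one; 4 1-(benzyloxy)-5-bromo-4-(bromomethyl)-2-methoxybenzene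
Product: 10 (4R)-4-benzyl-3-[(2R)-2-{[4-(benzyloxy)-2-bromo-5-methoxyphenyl]methyl}but-3-enoyl]-1,3-oxazolidin-2-one, via sodium Z-dienolate 9 (not isolated)
Conditions: NaN(SiMe3)2, THF, −78 °C; then 4, −78 → −40 °C
Reagents that add atoms: none
Why: Evans asymmetric alkylation: the chelated (Z)-sodium dienolate should react at its α-carbon with the reactive benzylic bromide on the face away from the C4 benzyl group of the auxiliary, which sets the (R) centre that becomes C3.

Step 6
Reactants: 10 (4R)-4-benzyl-3-[(2R)-2-{[4-(benzyloxy)-2-bromo-5-methoxyphenyl]methyl}but-3-enoyl]-1,3-oxazolidin-2-one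
Product: 11 (2R)-2-{[4-(benzyloxy)-2-bromo-5-methoxyphenyl]methyl}but-3-en-1-ol
Conditions: LiBH4, Et2O, H2O (1 equiv), 0 °C
Reagents that add atoms: none
Why: Reductive cleavage of the N-acyl oxazolidinone by LiBH4 at the exocyclic carbonyl should release the primary alcohol and the auxiliary without touching the α-centre, the aryl bromide or the alkene.

Step 7
Reactants: 11 (2R)-2-{[4-(benzyloxy)-2-bromo-5-methoxyphenyl]methyl}but-3-en-1-ol
Product: 12 {[(2R)-2-{[4-(benzyloxy)-2-bromo-5-methoxyphenyl]methyl}but-3-en-1-yl]oxy}(tert-butyl)diphenylsilane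
Conditions: TBDPSCl, imidazole, DMF, rt
Reagents that add atoms: tert-butyl(chloro)diphenylsilane, CC(C)(C)[Si](Cl)(c1ccccc1)c1ccccc1
Why: Imidazole-promoted silylation of the primary alcohol gives an ether that should survive n-BuLi and the Lewis acid of step 10.

Step 8
Reactants: 12 {[(2R)-2-{[4-(benzyloxy)-2-bromo-5-methoxyphenyl]methyl}but-3-en-1-yl]oxy}(tert-butyl)diphenylsilane
Product: 15 5-(benzyloxy)-2-[(2R)-2-({[tert-butyl(diphenyl)silyl]oxy}methyl)but-3-en-1-yl]-4-methoxybenzaldehyde, via aryllithium 13 (not isolated), via lithium hemiaminal alkoxide 14 (not isolated)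
Conditions: n-BuLi, THF, −78 °C; DMF, −78 → 0 °C; then H2O
Reagents that add atoms: N,N-dimethylformamide, CN(C)C=O
Why: Bromine–lithium exchange at −78 °C is faster than any deprotonation, and formylation of the aryllithium by DMF (Bouveault-type) should place the aldehyde para to the methoxyl.

Step 9
Reactants: 15 5-(benzyloxy)-2-[(2R)-2-({[tert-butyl(diphenyl)silyl]oxy}methyl)but-3-en-1-yl]-4-methoxybenzaldehyde; 16 allyltrimethylsilane
Product: 17 5-(benzyloxy)-2-[(2R,3E)-2-({[tert-butyl(diphenyl)silyl]oxy}methyl)-5-(trimethylsilyl)pent-3-en-1-yl]-4-methoxybenzaldehyde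
Conditions: 16 (4 equiv), second-generation Grubbs catalyst [1,3-bis(2,4,6-trimethylphenyl)imidazolidin-2-ylidene]RuCl2(=CHPh)(PCy3) (5 mol %), CH2Cl2, 40 °C
Reagents that add atoms: none
Why: Olefin cross-metathesis of the monosubstituted alkene with excess allyltrimethylsilane should give mainly the (E)-allylsilane with loss of ethene, and a minor (Z)-isomer need not be removed because step 10 should relay the same C2 configuration from either geometry.

Step 10
Reactants: 17 5-(benzyloxy)-2-[(2R,3E)-2-({[tert-butyl(diphenyl)silyl]oxy}methyl)-5-(trimethylsilyl)pent-3-en-1-yl]-4-methoxybenzaldehyde; 18 2,6-dimethoxyphenol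
Product: 21 4-[(1S,2R,3R)-7-(benzyloxy)-3-({[tert-butyl(diphenyl)silyl]oxy}methyl)-2-ethenyl-6-methoxy-1,2,3,4-tetrahydronaphthalen-1-yl]-2,6-dimethoxyphenol, via difluoroboryl tetralyl ether 19 (not isolated), via benzylic C1 cation 20 (not isolated)
Conditions: 18 (3 equiv), BF3·OEt2 (3 equiv), CH2Cl2, −78 → 0 °C
Reagents that add atoms: none
Why: BF3 activates the aldehyde, the allylsilane adds through its γ-carbon (anti SE2′) to form C1–C2 with loss of Me3SiF, and the benzylic C1–O bond of 19 then ionises to cation 20, which the phenol captures through the carbon para to its hydroxyl to form C1–C1′. The closest known reaction types are the intramolecular Hosomi–Sakurai allylation of aryl aldehydes and the Friedel–Crafts arylation of alkoxy-stabilised 1-tetralyl cations by phenols, run here in sequence without isolation; if the phenol condenses with the aldehyde first, the allylsilane closes onto the same cationic carbon and the outcome should be the same. Ring B closes in a 6-exo-trig mode at the carbonyl carbon through a chair-like transition state. C2 is controlled by C3: the silyloxymethyl group sits pseudo-equatorial and the C3–H bond eclipses the alkene to avoid allylic strain, so the emerging vinyl group should end up equatorial and trans to it. C1 is controlled by C2, the phenol adding to the planar cation anti to the vinyl group, and reversibility of the arylation under acid should favour the all-equatorial isomer. The step needs ionisation at C1 only and capture by the phenol rather than proton loss or attack by the C3 oxygen; the C6 methoxyl para to C1 secures the first, the bulky, weakly basic TBDPS ether and the excess of phenol the second, and the free hydroxyl of the phenol directs attack to its unhindered para carbon.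

Step 11
Reactants: 21 4-[(1S,2R,3R)-7-(benzyloxy)-3-({[tert-butyl(diphenyl)silyl]oxy}methyl)-2-ethenyl-6-methoxy-1,2,3,4-tetrahydronaphthalen-1-yl]-2,6-dimethoxyphenol
Product: 22 (1S,2R,3R)-7-(benzyloxy)-1-[4-(benzyloxy)-3,5-dimethoxyphenyl]-3-({[tert-butyl(diphenyl)silyl]oxy}methyl)-2-ethenyl-6-methoxy-1,2,3,4-tetrahydronaphthalene
Conditions: BnBr, K2CO3, DMF, rt
Reagents that add atoms: benzyl bromide, BrCc1ccccc1
Why: Williamson etherification of the acidic syringyl phenol masks the most oxidisable ring before the alkene is cleaved and lets both phenols be released together at the end.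

Step 12
Reactants: 22 (1S,2R,3R)-7-(benzyloxy)-1-[4-(benzyloxy)-3,5-dimethoxyphenyl]-3-({[tert-butyl(diphenyl)silyl]oxy}methyl)-2-ethenyl-6-methoxy-1,2,3,4-tetrahydronaphthalene
Product: 24 [(1S,2R,3R)-7-(benzyloxy)-1-[4-(benzyloxy)-3,5-dimethoxyphenyl]-3-({[tert-butyl(diphenyl)silyl]oxy}methyl)-6-methoxy-1,2,3,4-tetrahydronaphthalen-2-yl]methanol, via secondary ozonide 23 (not isolated)
Conditions: O3, CH2Cl2, −78 °C (stopped when 22 is consumed); then NaBH4, MeOH, −78 → 0 °C
Reagents that add atoms: ozone, [O-][O+]=O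
Why: Ozonolysis (1,3-dipolar cycloaddition, cycloreversion and recombination to the ozonide) followed by borohydride reduction should turn the vinyl group into the C2 hydroxymethyl arm without touching C2, the terminal alkene being far more reactive towards ozone at −78 °C than the alkoxyarenes.

Step 13
Reactants: 24 [(1S,2R,3R)-7-(benzyloxy)-1-[4-(benzyloxy)-3,5-dimethoxyphenyl]-3-({[tert-butyl(diphenyl)silyl]oxy}methyl)-6-methoxy-1,2,3,4-tetrahydronaphthalen-2-yl]methanol
Product: 25 [(1S,2R,3R)-7-(benzyloxy)-1-[4-(benzyloxy)-3,5-dimethoxyphenyl]-6-methoxy-1,2,3,4-tetrahydronaphthalene-2,3-diyl]dimethanol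
Conditions: Bu4NF, THF, rt
Reagents that add atoms: none
Why: Fluoride-induced cleavage of the Si–O bond (desilylation) should free the C3 hydroxymethyl arm without affecting the benzyl ethers.

Step 14
Reactants: 25 [(1S,2R,3R)-7-(benzyloxy)-1-[4-(benzyloxy)-3,5-dimethoxyphenyl]-6-methoxy-1,2,3,4-tetrahydronaphthalene-2,3-diyl]dimethanol
Product: 26 [(1S,2R,3R)-7-(benzyloxy)-1-[4-(benzyloxy)-3,5-dimethoxyphenyl]-6-methoxy-1,2,3,4-tetrahydronaphthalene-2,3-diyl]bis(methylene) diacetate
Conditions: Ac2O, pyridine, DMAP (cat.), CH2Cl2, rt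
Reagents that add atoms: acetic anhydride, CC(=O)OC(C)=O
Why: DMAP-catalysed acetylation of the two primary alcohols should be clean because no other nucleophilic group is present.

Step 15
Reactants: 26 [(1S,2R,3R)-7-(benzyloxy)-1-[4-(benzyloxy)-3,5-dimethoxyphenyl]-6-methoxy-1,2,3,4-tetrahydronaphthalene-2,3-diyl]bis(methylene) diacetate
Product: 27 [(1S,2R,3R)-7-hydroxy-1-(4-hydroxy-3,5-dimethoxyphenyl)-6-methoxy-1,2,3,4-tetrahydronaphthalene-2,3-diyl]bis(methylene) diacetate
Conditions: H2 (1 atm), 10% Pd/C, EtOAc, rt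
Reagents that add atoms: none
Why: Catalytic hydrogenolysis of the two aryl benzyl ethers over palladium on carbon in a neutral solvent should leave the primary acetates and the three stereocentres untouched.

**Compound list**

1 | 4-(benzyloxy)-3-methoxybenzaldehyde (O-benzylvanillin) | COc1cc(C=O)ccc1OCc1ccccc1 | starting material
2 | 4-(benzyloxy)-2-bromo-5-methoxybenzaldehyde | COc1cc(C=O)c(Br)cc1OCc1ccccc1 | intermediate
3 | [4-(benzyloxy)-2-bromo-5-methoxyphenyl]methanol | COc1cc(CO)c(Br)cc1OCc1ccccc1 | intermediate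
4 | 1-(benzyloxy)-5-bromo-4-(bromomethyl)-2-methoxybenzene | COc1cc(CBr)c(Br)cc1OCc1ccccc1 | intermediate
5 | (R)-4-benzyl-2-oxazolidinone | O=C1N[C@H](Cc2ccccc2)CO1 | starting material
6 | but-3-enoic acid | C=CCC(=O)O | starting material
7 | but-3-enoic pivalic anhydride (formed in the flask) | C=CCC(=O)OC(=O)C(C)(C)C | intermediate
8 | (4R)-4-benzyl-3-(but-3-enoyl)-1,3-oxazolidin-2-one | C=CCC(=O)N1[C@H](Cc2ccccc2)COC1=O | intermediate
9 | sodium (Z)-dienolate of 8 (formed in the flask) | [Na+].[O-]/C(=C\C=C)N1[C@H](Cc2ccccc2)COC1=O | intermediate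
10 | (4R)-4-benzyl-3-[(2R)-2-{[4-(benzyloxy)-2-bromo-5-methoxyphenyl]methyl}but-3-enoyl]-1,3-oxazolidin-2-one | C=C[C@@H](Cc1cc(OC)c(OCc2ccccc2)cc1Br)C(=O)N1[C@H](Cc2ccccc2)COC1=O | intermediate
11 | (2R)-2-{[4-(benzyloxy)-2-bromo-5-methoxyphenyl]methyl}but-3-en-1-ol | C=C[C@@H](Cc1cc(OC)c(OCc2ccccc2)cc1Br)CO | intermediate
12 | {[(2R)-2-{[4-(benzyloxy)-2-bromo-5-methoxyphenyl]methyl}but-3-en-1-yl]oxy}(tert-butyl)diphenylsilane | C=C[C@@H](Cc1cc(OC)c(OCc2ccccc2)cc1Br)CO[Si](c1ccccc1)(c1ccccc1)C(C)(C)C | intermediate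
13 | aryllithium from 12 (Li in place of Br; formed in the flask) | C=C[C@@H](Cc1cc(OC)c(OCc2ccccc2)cc1[Li])CO[Si](c1ccccc1)(c1ccccc1)C(C)(C)C | intermediate
14 | lithium hemiaminal alkoxide, DMF adduct of 13 (carbinol carbon unspecified; formed in the flask) | C=C[C@@H](Cc1cc(OC)c(OCc2ccccc2)cc1C(O[Li])N(C)C)CO[Si](c1ccccc1)(c1ccccc1)C(C)(C)C | intermediate
15 | 5-(benzyloxy)-2-[(2R)-2-({[tert-butyl(diphenyl)silyl]oxy}methyl)but-3-en-1-yl]-4-methoxybenzaldehyde | C=C[C@@H](Cc1cc(OC)c(OCc2ccccc2)cc1C=O)CO[Si](c1ccccc1)(c1ccccc1)C(C)(C)C | intermediate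
16 | allyltrimethylsilane | C=CC[Si](C)(C)C | starting material
17 | 5-(benzyloxy)-2-[(2R,3E)-2-({[tert-butyl(diphenyl)silyl]oxy}methyl)-5-(trimethylsilyl)pent-3-en-1-yl]-4-methoxybenzaldehyde | C[Si](C)(C)C/C=C/[C@@H](Cc1cc(OC)c(OCc2ccccc2)cc1C=O)CO[Si](c1ccccc1)(c1ccccc1)C(C)(C)C | intermediate
18 | 2,6-dimethoxyphenol | COc1cccc(OC)c1O | starting material
19 | difluoroboryl ether of the cyclised (2S,3R)-2-ethenyl-1-tetralol, both C1 epimers (formed in the flask) | COc1cc2c(cc1OCc1ccccc1)C(OB(F)F)[C@@H](C=C)[C@H](CO[Si](c1ccccc1)(c1ccccc1)C(C)(C)C)C2 | intermediate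
20 | C1 benzylic cation derived from 19 (formed in the flask) | COc1cc2c(cc1OCc1ccccc1)[CH+][C@@H](C=C)[C@H](CO[Si](c1ccccc1)(c1ccccc1)C(C)(C)C)C2 | intermediate
21 | 4-[(1S,2R,3R)-7-(benzyloxy)-3-({[tert-butyl(diphenyl)silyl]oxy}methyl)-2-ethenyl-6-methoxy-1,2,3,4-tetrahydronaphthalen-1-yl]-2,6-dimethoxyphenol | COc1cc2c(cc1OCc1ccccc1)[C@H](c1cc(OC)c(O)c(OC)c1)[C@@H](C=C)[C@H](CO[Si](c1ccccc1)(c1ccccc1)C(C)(C)C)C2 | intermediate
22 | (1S,2R,3R)-7-(benzyloxy)-1-[4-(benzyloxy)-3,5-dimethoxyphenyl]-3-({[tert-butyl(diphenyl)silyl]oxy}methyl)-2-ethenyl-6-methoxy-1,2,3,4-tetrahydronaphthalene | COc1cc2c(cc1OCc1ccccc1)[C@H](c1cc(OC)c(OCc3ccccc3)c(OC)c1)[C@@H](C=C)[C@H](CO[Si](c1ccccc1)(c1ccccc1)C(C)(C)C)C2 | intermediate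
23 | secondary ozonide of 22 (1,2,4-trioxolan-3-yl group on C2, trioxolane carbon unspecified; formed in the flask) | COc1cc2c(cc1OCc1ccccc1)[C@H](c1cc(OC)c(OCc3ccccc3)c(OC)c1)[C@@H](C1OCOO1)[C@H](CO[Si](c1ccccc1)(c1ccccc1)C(C)(C)C)C2 | intermediate
24 | [(1S,2R,3R)-7-(benzyloxy)-1-[4-(benzyloxy)-3,5-dimethoxyphenyl]-3-({[tert-butyl(diphenyl)silyl]oxy}methyl)-6-methoxy-1,2,3,4-tetrahydronaphthalen-2-yl]methanol | COc1cc2c(cc1OCc1ccccc1)[C@H](c1cc(OC)c(OCc3ccccc3)c(OC)c1)[C@@H](CO)[C@H](CO[Si](c1ccccc1)(c1ccccc1)C(C)(C)C)C2 | intermediate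
25 | [(1S,2R,3R)-7-(benzyloxy)-1-[4-(benzyloxy)-3,5-dimethoxyphenyl]-6-methoxy-1,2,3,4-tetrahydronaphthalene-2,3-diyl]dimethanol | COc1cc2c(cc1OCc1ccccc1)[C@H](c1cc(OC)c(OCc3ccccc3)c(OC)c1)[C@@H](CO)[C@H](CO)C2 | intermediate
26 | [(1S,2R,3R)-7-(benzyloxy)-1-[4-(benzyloxy)-3,5-dimethoxyphenyl]-6-methoxy-1,2,3,4-tetrahydronaphthalene-2,3-diyl]bis(methylene) diacetate | COc1cc2c(cc1OCc1ccccc1)[C@H](c1cc(OC)c(OCc3ccccc3)c(OC)c1)[C@@H](COC(C)=O)[C@H](COC(C)=O)C2 | intermediate
27 | [(1S,2R,3R)-7-hydroxy-1-(4-hydroxy-3,5-dimethoxyphenyl)-6-methoxy-1,2,3,4-tetrahydronaphthalene-2,3-diyl]bis(methylene) diacetate (CNP0265800.1) | COc1cc2c(cc1O)[C@H](c1cc(OC)c(O)c(OC)c1)[C@@H](COC(C)=O)[C@H](COC(C)=O)C2 | target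

**Step count**

Total: 15 steps. Longest linear sequence: 14 steps (from 1 through steps 1–3 and 5–15; step 4 is the side branch that prepares 8).

**Steps most likely to fail**

1. Step 10. The cation at C1 may be diverted before the phenol reaches it (proton loss towards a dihydronaphthalene, capture by a second electron-rich ring, cleavage of the silyl ether by the Lewis acid), or the phenol may attack with poor regio- or facial selectivity.
Fallback, setting out from 17 and coming back to the route at 22 (step 11 is then skipped): ring C is brought in as an organometallic with its position and protecting group already fixed. Commercial 4-bromo-2,6-dimethoxyphenol would be benzylated (BnBr, K2CO3, DMF) to 2-(benzyloxy)-5-bromo-1,3-dimethoxybenzene F1. Bromine–lithium exchange (n-BuLi, THF, −78 °C) would give [4-(benzyloxy)-3,5-dimethoxyphenyl]lithium F2, and its addition to aldehyde 17 would give the diarylmethanol F3 as a mixture of carbinol epimers. Anhydrous FeCl3 (10 mol %) in CH2Cl2 at −40 → 0 °C should then ionise the doubly benzylic alcohol, and the allylsilane should close ring B onto the diarylmethyl cation. This is the known Lewis-acid allylation of benzhydrols by allylsilanes, here intramolecular. A chair-like closure with the aryl, vinyl and silyloxymethyl groups equatorial should give 22.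

2. Step 5. The dienolate may alkylate at its γ-carbon, the double bond may move into conjugation, or the doubly activated α-centre of the product may be enolised again and lose its configuration.
Fallback, setting out from 5 and 4 and coming back to the route at 12: the vinyl group is carried as a saturated selenide so that an ordinary enolate is alkylated. γ-Butyrolactone would be opened by PhSeNa (from (PhSe)2 and NaBH4, DMF, 120 °C) to 4-(phenylselanyl)butanoic acid F4. Acylation of 5 under the conditions of step 4 would give (4R)-4-benzyl-3-[4-(phenylselanyl)butanoyl]-1,3-oxazolidin-2-one F5. Alkylation with 4 under the conditions of step 5 should give, by the same facial control, (4R)-4-benzyl-3-[(2R)-2-{[4-(benzyloxy)-2-bromo-5-methoxyphenyl]methyl}-4-(phenylselanyl)butanoyl]-1,3-oxazolidin-2-one F6. LiBH4 would then give (2R)-2-{[4-(benzyloxy)-2-bromo-5-methoxyphenyl]methyl}-4-(phenylselanyl)butan-1-ol F7, and TBDPSCl with imidazole its silyl ether {[(2R)-2-{[4-(benzyloxy)-2-bromo-5-methoxyphenyl]methyl}-4-(phenylselanyl)butyl]oxy}(tert-butyl)diphenylsilane F8. Oxidation with H2O2 and pyridine in CH2Cl2 (0 °C → rt) and selenoxide syn-elimination should reveal the vinyl group and give 12.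

3. Step 12. Ozone may over-oxidise the three alkoxy-substituted rings or the benzyl ethers before the alkene is fully consumed.
Fallback, setting out from 22 and coming back to the route at 24: the alkene is cleaved without ozone. Dihydroxylation with OsO4 (cat.) and NMO in acetone–water would give 1-[(1S,2R,3R)-7-(benzyloxy)-1-[4-(benzyloxy)-3,5-dimethoxyphenyl]-3-({[tert-butyl(diphenyl)silyl]oxy}methyl)-6-methoxy-1,2,3,4-tetrahydronaphthalen-2-yl]ethane-1,2-diol F9 (carbinol carbon as a mixture). Glycol cleavage with NaIO4 in THF–water would give (1S,2R,3R)-7-(benzyloxy)-1-[4-(benzyloxy)-3,5-dimethoxyphenyl]-3-({[tert-butyl(diphenyl)silyl]oxy}methyl)-6-methoxy-1,2,3,4-tetrahydronaphthalene-2-carbaldehyde F10. Its C2 centre is epimerisable, but the all-trans arrangement is the more stable one. NaBH4 in MeOH would then give 24.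

Further compounds
F1 | step 10 | 2-(benzyloxy)-5-bromo-1,3-dimethoxybenzene | COc1cc(Br)cc(OC)c1OCc1ccccc1
F2 | step 10 | [4-(benzyloxy)-3,5-dimethoxyphenyl]lithium | COc1cc([Li])cc(OC)c1OCc1ccccc1
F3 | step 10 | [4-(benzyloxy)-3,5-dimethoxyphenyl]{5-(benzyloxy)-2-[(2R,3E)-2-({[tert-butyl(diphenyl)silyl]oxy}methyl)-5-(trimethylsilyl)pent-3-en-1-yl]-4-methoxyphenyl}methanol | C[Si](C)(C)C/C=C/[C@@H](Cc1cc(OC)c(OCc2ccccc2)cc1C(O)c1cc(OC)c(OCc2ccccc2)c(OC)c1)CO[Si](c1ccccc1)(c1ccccc1)C(C)(C)C
F4 | step 5 | 4-(phenylselanyl)butanoic acid | OC(=O)CCC[Se]c1ccccc1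
F5 | step 5 | (4R)-4-benzyl-3-[4-(phenylselanyl)butanoyl]-1,3-oxazolidin-2-one | O=C(CCC[Se]c1ccccc1)N1[C@H](Cc2ccccc2)COC1=O
F6 | step 5 | (4R)-4-benzyl-3-[(2R)-2-{[4-(benzyloxy)-2-bromo-5-methoxyphenyl]methyl}-4-(phenylselanyl)butanoyl]-1,3-oxazolidin-2-one | C(C[Se]c1ccccc1)[C@@H](Cc1cc(OC)c(OCc2ccccc2)cc1Br)C(=O)N1[C@H](Cc2ccccc2)COC1=O
F7 | step 5 | (2R)-2-{[4-(benzyloxy)-2-bromo-5-methoxyphenyl]methyl}-4-(phenylselanyl)butan-1-ol | C(C[Se]c1ccccc1)[C@@H](Cc1cc(OC)c(OCc2ccccc2)cc1Br)CO
F8 | step 5 | {[(2R)-2-{[4-(benzyloxy)-2-bromo-5-methoxyphenyl]methyl}-4-(phenylselanyl)butyl]oxy}(tert-butyl)diphenylsilane | C(C[Se]c1ccccc1)[C@@H](Cc1cc(OC)c(OCc2ccccc2)cc1Br)CO[Si](c1ccccc1)(c1ccccc1)C(C)(C)C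
F9 | step 12 | 1-[(1S,2R,3R)-7-(benzyloxy)-1-[4-(benzyloxy)-3,5-dimethoxyphenyl]-3-({[tert-butyl(diphenyl)silyl]oxy}methyl)-6-methoxy-1,2,3,4-tetrahydronaphthalen-2-yl]ethane-1,2-diol | COc1cc2c(cc1OCc1ccccc1)[C@H](c1cc(OC)c(OCc3ccccc3)c(OC)c1)[C@@H](C(O)CO)[C@H](CO[Si](c1ccccc1)(c1ccccc1)C(C)(C)C)C2
F10 | step 12 | (1S,2R,3R)-7-(benzyloxy)-1-[4-(benzyloxy)-3,5-dimethoxyphenyl]-3-({[tert-butyl(diphenyl)silyl]oxy}methyl)-6-methoxy-1,2,3,4-tetrahydronaphthalene-2-carbaldehyde | COc1cc2c(cc1OCc1ccccc1)[C@H](c1cc(OC)c(OCc3ccccc3)c(OC)c1)[C@@H](C=O)[C@H](CO[Si](c1ccccc1)(c1ccccc1)C(C)(C)C)C2
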